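## Retrosynthetic overview

1. The bicyclo[3.2.1]octenedione (bonds C14–C8' and C15–C13') is cut by a perezone-type [5+2] cycloaddition between hydroxy-para-quinone 17 and the terminal C14=C15 bond of tetraene 37, whose labdane half is still acyclic (rings A and B open).
2. Quinone half: an enantioselective proton-initiated bicyclization builds rings A' and B' (ferruginol methyl ether), a Wolff rearrangement contracts ring B' to the five-membered ring, and the arene is then oxidised to the hydroxyquinone.
3. Labdane half: an Ireland–Claisen rearrangement sets C9 and the quaternary C10; the chain is then given the C5=C4 enoate, the C6 selenide, the C8 methylene, the C3 chloride and the C12–C15 diene.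
4. Enabling feature: C4 is the quaternary α-carbon and C5 the β-carbon of the C18 carboxyl group, both next to quaternary C10. As the enoate C5=C4(CH3)–C18O2R this unit accepts a C6 radical at C5 (ring B), and the C4 ester enolate then alkylates C3 (ring A, closed last).
5. Ring order: A' and B' (step 3), contraction of B' (step 6), the five- and seven-membered rings of the bicyclooctane (step 22), ring B then ring A (step 24).

Key step: step 24

Remarks and assumptions:
- Locants: the acid half carries labdane numbering (C1–C20, carboxyl C18), also in its acyclic precursors. The ring-contracted abietane half carries primed abietane numbering (five-membered ring C5', C6', C8', C9', C10'; formyl carbon C7').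
- Assumption: the (R)-configured ligand in step 3 is taken to give the 5'S,10'S series; if the sense of induction is the opposite, the (S)-ligand is used.
- Assumption: the 6'α-carbonyl epimer (cis to H-5', trans to C4' and to the C10' methyl group) is the thermodynamically preferred one; steps 6 and 9 rely on this.
- The geometry of the C4=C5 enoate has no consequence, because both carbons become sp3 in step 24.

## Route

Step 1
Reactants: 1 2-isopropylanisole
Product: 2 4-(chloromethyl)-1-methoxy-2-(propan-2-yl)benzene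
Conditions: (CH2O)n, conc. HCl, ZnCl2 (cat.), AcOH, 50 °C
Reagents that add atoms: formaldehyde (C=O); hydrogen chloride (Cl)
Why: Blanc chloromethylation should occur para to the methoxy group, the most activated position that is not crowded by the isopropyl group.

Step 2
Reactants: 2 4-(chloromethyl)-1-methoxy-2-(propan-2-yl)benzene; 3 geranyl chloride
Product: 5 4-[(3E)-4,8-dimethylnona-3,7-dien-1-yl]-1-methoxy-2-(propan-2-yl)benzene, via benzylic Grignard reagent 4 (not isolated)
Conditions: Mg, THF, 0 °C; then 3, Li2CuCl4 (cat.), THF, −10 → 23 °C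
Reagents that add atoms: none
Why: Li2CuCl4-catalysed coupling of a benzylic Grignard reagent with a primary allylic chloride should occur at the CH2Cl carbon without allylic transposition, so the E alkene is kept.

Step 3
Reactants: 5 4-[(3E)-4,8-dimethylnona-3,7-dien-1-yl]-1-methoxy-2-(propan-2-yl)benzene
Product: 6 ferruginol methyl ether
Conditions: (R)-3,3'-dichloro-1,1'-bi-2-naphthol·SbCl5 (0.5 equiv), CH2Cl2, −78 °C
Reagents that add atoms: none
Why: Enantioselective proton-initiated cationic polyene cyclization: chair–chair folding of the E alkene gives the trans-fused rings A' and B' (H-5' anti to the C10' methyl group), the arene closes ring B' at C9' (para to isopropyl), and the chiral acid selects the face of the terminal alkene, setting C5' and C10'.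

Step 4
Reactants: 6 ferruginol methyl ether
Product: 7 sugiol methyl ether
Conditions: CrO3, AcOH/H2O, 23 °C
Reagents that add atoms: chromium trioxide (O=[Cr](=O)=O)
Why: Benzylic oxidation of the ring methylene C7', which is activated by the para methoxy group, gives the aryl ketone, a known conversion in this abietatriene class.

Step 5
Reactants: 7 sugiol methyl ether
Product: 9 6-diazo-12-methoxyabieta-8,11,13-trien-7-one, via trifluoroacetyl ketone 8 (not isolated)
Conditions: LiN(SiMe3)2, THF, −78 °C; CF3CO2CH2CF3; then MsN3, Et3N, H2O, MeCN, 23 °C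
Reagents that add atoms: methanesulfonyl azide (CS(=O)(=O)N=[N+]=[N-])
Why: Regitz-type diazo transfer with trifluoroacetyl activation: the kinetic enolate is acylated at C6' and the 1,3-dicarbonyl takes up the diazo group with loss of the trifluoroacetyl group, while C5' cannot enolise towards the ketone and keeps its configuration.

Step 6
Reactants: 9 6-diazo-12-methoxyabieta-8,11,13-trien-7-one
Product: 11 methyl (4aS,9R,9aS)-6-methoxy-1,1,4a-trimethyl-7-(propan-2-yl)-2,3,4,4a,9,9a-hexahydro-1H-fluorene-9-carboxylate, via ketene 10 (not isolated)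
Conditions: hν (medium-pressure Hg lamp, Pyrex), MeOH, 23 °C; then NaOMe (cat.), MeOH, 23 °C
Reagents that add atoms: methanol (CO)
Why: Photochemical Wolff rearrangement: the aryl carbon C8' migrates from C7' to C6' with loss of N2 and contracts ring B' to the five-membered ring, methanol traps the ketene, and NaOMe should equilibrate C6' to the 6'α-ester.

Step 7
Reactants: 11 methyl (4aS,9R,9aS)-6-methoxy-1,1,4a-trimethyl-7-(propan-2-yl)-2,3,4,4a,9,9a-hexahydro-1H-fluorene-9-carboxylate
Product: 12 methyl (4aS,9R,9aS)-6-hydroxy-1,1,4a-trimethyl-7-(propan-2-yl)-2,3,4,4a,9,9a-hexahydro-1H-fluorene-9-carboxylate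
Conditions: BBr3, CH2Cl2, −78 → 0 °C
Reagents that add atoms: none
Why: Lewis-acid cleavage of the aryl methyl ether should be much faster than attack on the methyl ester at this temperature.

Step 8
Reactants: 12 methyl (4aS,9R,9aS)-6-hydroxy-1,1,4a-trimethyl-7-(propan-2-yl)-2,3,4,4a,9,9a-hexahydro-1H-fluorene-9-carboxylate
Product: 13 (4aS,9R,9aS)-9-(hydroxymethyl)-1,1,4a-trimethyl-7-(propan-2-yl)-2,3,4,4a,9,9a-hexahydro-1H-fluoren-6-ol
Conditions: LiAlH4, THF, 0 °C
Reagents that add atoms: none
Why: Hydride reduction of the ester to the primary alcohol (the phenol is carried as its aluminate) also freezes the C6' configuration.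

Step 9
Reactants: 13 (4aS,9R,9aS)-9-(hydroxymethyl)-1,1,4a-trimethyl-7-(propan-2-yl)-2,3,4,4a,9,9a-hexahydro-1H-fluoren-6-ol
Product: 17 (4aS,9R,9aS)-6-hydroxy-1,1,4a-trimethyl-5,8-dioxo-7-(propan-2-yl)-2,3,4,4a,5,8,9,9a-octahydro-1H-fluorene-9-carbaldehyde, via ortho-quinone aldehyde 14 (not isolated), via arylthio catechol 15 (not isolated), via arylthio ortho-quinone 16 (not isolated)
Conditions: IBX (3.5 equiv), DMF, 23 °C; then C6F5SH, 0 °C; then IBX (1.2 equiv); then NaOH, MeOH/H2O, 0 °C; HCl work-up
Reagents that add atoms: 2-iodoxybenzoic acid (O=C1OI(=O)(O)c2ccccc12); sodium hydroxide ([Na+].[OH-])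
Why: IBX should oxidise the primary alcohol to the aldehyde and the para-blocked phenol at its free ortho carbon C11' to the ortho-quinone; thiol conjugate addition at C14', re-oxidation and hydroxide addition–elimination at C14' with tautomerisation then give the hydroxy-para-quinone, and the base only moves C6' towards the preferred 6'α-aldehyde.

Step 10
Reactants: 18 5-chloropent-1-yne
Product: 20 (3E)-7-chloro-4-methylhept-3-en-2-one, via alkenylalane 19 (not isolated)
Conditions: Me3Al, Cp2ZrCl2 (cat.), CH2Cl2, 0 → 23 °C; then AcCl, 0 °C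
Reagents that add atoms: trimethylaluminium (C[Al](C)C); acetyl chloride (CC(Cl)=O)
Why: Zirconium-catalysed Negishi carboalumination adds CH3 and Al syn across the alkyne with Al at the terminus, and acylation of the alkenylalane with retention should give the E enone.

Step 11
Reactants: 20 (3E)-7-chloro-4-methylhept-3-en-2-one
Product: 21 (2R,3E)-7-chloro-4-methylhept-3-en-2-ol
Conditions: (S)-2-methyl-CBS-oxazaborolidine (cat.), BH3·SMe2, THF, −30 °C
Reagents that add atoms: none
Why: Corey–Bakshi–Shibata reduction: with the alkenyl group as the large and CH3 as the small substituent, the (S)-catalyst should give the (R)-allylic alcohol, the centre that later controls C9 and C10.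

Step 12
Reactants: 21 (2R,3E)-7-chloro-4-methylhept-3-en-2-ol; 22 hex-4-ynoic acid
Product: 23 (2R,3E)-7-chloro-4-methylhept-3-en-2-yl hex-4-ynoate
Conditions: DCC, DMAP (cat.), CH2Cl2, 0 → 23 °C
Reagents that add atoms: none
Why: Steglich esterification acylates the secondary allylic alcohol without touching its stereocentre.

Step 13
Reactants: 23 (2R,3E)-7-chloro-4-methylhept-3-en-2-yl hex-4-ynoate
Product: 26 (2R,3S,4E)-2-(but-2-yn-1-yl)-3-(3-chloropropyl)-3-methylhex-4-enoic acid, via Z silyl ketene acetal 24 (not isolated), via silyl ester 25 (not isolated)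
Conditions: LiN(iPr)2, THF/DMPU (4:1), −78 °C; t-BuMe2SiCl; −78 → 50 °C; then 1 M HCl
Reagents that add atoms: none
Why: Ireland–Claisen rearrangement: enolisation in THF/DMPU should give the Z silyl ketene acetal, and the chair transition state with the carbinol CH3 equatorial transfers the carbinol configuration to C9 and to the quaternary C10 (C11 chain and chloropropyl chain equatorial, C10 methyl axial) and gives the E-propenyl group.

Step 14
Reactants: 26 (2R,3S,4E)-2-(but-2-yn-1-yl)-3-(3-chloropropyl)-3-methylhex-4-enoic acid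
Product: 27 (2R,3S,4E)-2-(but-2-yn-1-yl)-3-(3-chloropropyl)-N-methoxy-N,3-dimethylhex-4-enamide
Conditions: MeNHOMe·HCl, EDC·HCl, HOBt (cat.), iPr2NEt, CH2Cl2, 0 → 23 °C
Reagents that add atoms: N,O-dimethylhydroxylamine hydrochloride (CNOC.Cl)
Why: Carbodiimide coupling gives the Weinreb amide, and the hindered α-centre C9 should not epimerise under these mild conditions.

Step 15
Reactants: 27 (2R,3S,4E)-2-(but-2-yn-1-yl)-3-(3-chloropropyl)-N-methoxy-N,3-dimethylhex-4-enamide
Product: 28 (2R,3R)-2-(but-2-yn-1-yl)-6-chloro-3-formyl-N-methoxy-N,3-dimethylhexanamide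
Conditions: O3, CH2Cl2/pyridine, −78 °C; then PPh3, −78 → 23 °C
Reagents that add atoms: ozone ([O-][O+]=O)
Why: Ozonolysis cleaves the only alkene (the internal alkyne reacts far more slowly) and reductive work-up gives the aldehyde at C5 on the quaternary C10.

Step 16
Reactants: 29 triethyl 2-phosphonopropionate; 30 2-(trimethylsilyl)ethanol
Product: 31 2-(trimethylsilyl)ethyl 2-(diethoxyphosphoryl)propanoate
Conditions: DMAP (cat.), toluene, reflux, EtOH distilled off
Reagents that add atoms: none
Why: DMAP-catalysed transesterification exchanges only the carboxylic ester and is driven by removal of ethanol.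

Step 17
Reactants: 28 (2R,3R)-2-(but-2-yn-1-yl)-6-chloro-3-formyl-N-methoxy-N,3-dimethylhexanamide; 31 2-(trimethylsilyl)ethyl 2-(diethoxyphosphoryl)propanoate
Product: 32 2-(trimethylsilyl)ethyl (2E,4S,5R)-4-(3-chloropropyl)-5-[methoxy(methyl)carbamoyl]-2,4-dimethylnon-2-en-7-ynoate
Conditions: 31, NaH, THF, 0 °C; then 28, 0 → 23 °C
Reagents that add atoms: none
Why: Horner–Wadsworth–Emmons olefination of the hindered aldehyde installs the C5=C4(CH3)–C18 enoate, and the phosphonate anion is too weak a base to epimerise C9.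

Step 18
Reactants: 32 2-(trimethylsilyl)ethyl (2E,4S,5R)-4-(3-chloropropyl)-5-[methoxy(methyl)carbamoyl]-2,4-dimethylnon-2-en-7-ynoate
Product: 33 2-(trimethylsilyl)ethyl (2E,4S,5R)-5-(but-2-yn-1-yl)-4-(3-chloropropyl)-2,4-dimethyl-6-oxoocta-2,7-dienoate
Conditions: CH2=CHMgBr, THF, −78 → −20 °C; cold 1 M HCl quench
Reagents that add atoms: vinylmagnesium bromide (C=C[Mg]Br)
Why: Weinreb ketone synthesis: the chelated tetrahedral intermediate prevents over-addition, the hindered α-methyl enoate should be spared, and the acidic quench prevents conjugate addition of the released amine.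

Step 19
Reactants: 33 2-(trimethylsilyl)ethyl (2E,4S,5R)-5-(but-2-yn-1-yl)-4-(3-chloropropyl)-2,4-dimethyl-6-oxoocta-2,7-dienoate
Product: 34 2-(trimethylsilyl)ethyl (2E,4S,5R)-5-(but-2-yn-1-yl)-4-(3-chloropropyl)-2,4-dimethyl-6-oxo-8-(phenylselanyl)oct-2-enoate
Conditions: PhSeH, Et3N (cat.), CH2Cl2, 0 °C
Reagents that add atoms: benzeneselenol ([SeH]c1ccccc1)
Why: Michael addition of the selenol to the unhindered vinyl ketone, much faster than to the β-branched enoate, places the radical precursor on C6.

Step 20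
Reactants: 34 2-(trimethylsilyl)ethyl (2E,4S,5R)-5-(but-2-yn-1-yl)-4-(3-chloropropyl)-2,4-dimethyl-6-oxo-8-(phenylselanyl)oct-2-enoate
Product: 35 2-(trimethylsilyl)ethyl (2E,4S,5S)-5-(but-2-yn-1-yl)-4-(3-chloropropyl)-2,4-dimethyl-6-methylidene-8-(phenylselanyl)oct-2-enoate
Conditions: Zn, CH2Br2, TiCl4, THF/CH2Cl2, 0 → 23 °C
Reagents that add atoms: dibromomethane (BrCBr)
Why: Takai–Lombardo methylenation is non-basic and ketone-selective, so the C8 ketone becomes the C8=C17 methylene without epimerising C9 or touching the ester.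

Step 21
Reactants: 35 2-(trimethylsilyl)ethyl (2E,4S,5S)-5-(but-2-yn-1-yl)-4-(3-chloropropyl)-2,4-dimethyl-6-methylidene-8-(phenylselanyl)oct-2-enoate
Product: 37 2-(trimethylsilyl)ethyl (2E,4S,5S,7E)-4-(3-chloropropyl)-2,4,8-trimethyl-5-[4-(phenylselanyl)but-1-en-2-yl]deca-2,7,9-trienoate, via alkenylzirconocene 36 (not isolated)
Conditions: Cp2Zr(H)Cl, THF, 0 → 23 °C; then ZnCl2, Pd(PPh3)4 (cat.), CH2=CHBr, THF, 23 °C
Reagents that add atoms: vinyl bromide (C=CBr)
Why: syn-Hydrozirconation of the methyl alkyne should place zirconium on the less hindered, methyl-bearing carbon C13 (the 1,1-disubstituted alkene reacts far more slowly), and Negishi coupling with retention gives the E-trisubstituted diene.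

Step 22
Reactants: 17 (4aS,9R,9aS)-6-hydroxy-1,1,4a-trimethyl-5,8-dioxo-7-(propan-2-yl)-2,3,4,4a,5,8,9,9a-octahydro-1H-fluorene-9-carbaldehyde; 37 2-(trimethylsilyl)ethyl (2E,4S,5S,7E)-4-(3-chloropropyl)-2,4,8-trimethyl-5-[4-(phenylselanyl)but-1-en-2-yl]deca-2,7,9-trienoate
Product: 38 5+2 cycloadduct with acyclic labdane chain and free 7'-aldehyde
Conditions: BF3·OEt2 (1.2 equiv), CH2Cl2, −78 → −40 °C
Reagents that add atoms: none
Why: Proposed new method: activation at O11' makes C11' the centre of a pentadienyl cation C8'=C9'–C11'(+)–C12'(OH)=C13' whose termini add across the terminal C14=C15 bond (C15 to C13', then the allyl cation at C14 collapses onto C8') and loss of the O12' proton leaves the diosphenol; the closest known reaction types are the intramolecular perezone-to-pipitzol [5+2] cycloaddition and the Lewis-acid-promoted intermolecular [5+2] of 2-alkoxy-1,4-benzoquinones with styrenes; the substituted carbon C14 should go to the flat ring-fusion terminus C8' and not to the isopropyl-bearing C13', the diene should approach the α-face anti to the axial C10' methyl group, and an endo arrangement (C12=C13 under the C9'–C11' unit) sets C14, C8' and C13'.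

Step 23
Reactants: 38 5+2 cycloadduct with acyclic labdane chain and free 7'-aldehyde
Product: 39 7'-dimethyl acetal of cycloadduct 38
Conditions: HC(OMe)3, MeOH, PPTS (cat.), 23 °C
Reagents that add atoms: methanol (CO); trimethyl orthoformate (COC(OC)OC)
Why: Acetalisation should be selective for the aldehyde, because both ketones are flanked by fully substituted carbons, and it masks the acidic H-6' for the base stage of step 24.

Step 24
Reactants: 39 7'-dimethyl acetal of cycloadduct 38
Product: 41 2-(trimethylsilyl)ethyl ester and 7'-dimethyl acetal of the target, via ring-B monocycle 40 (not isolated)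
Conditions: (Me3Si)3SiH, AIBN (cat.), toluene, 80 °C, slow addition; then THF/DMPU, KN(SiMe3)2 (4 equiv), −78 → 0 °C
Reagents that add atoms: none
Why: The silyl radical abstracts the phenylselanyl group at C6, the primary C6 radical adds 6-exo-trig to C5, the β-carbon of the C5=C4(CH3)–C18O2R enoate (ring B, bond C5–C6), and the α-ester radical at C4 is reduced by the silane to give 40; KN(SiMe3)2 then deprotonates C4 and the ester enolate displaces chloride at C3 in a 6-exo-tet alkylation (ring A, bond C3–C4, closed last). The closest known reaction types are the alkyl radical cyclization onto an α,β-unsaturated ester and the intramolecular alkylation of an α-branched ester enolate. C5 is set in a chair-like transition state in which the C11 chain on C9, the chloropropyl chain on C10 and the enoate are equatorial and the C10 methyl group is axial, so H-5 ends anti to the C10 methyl group (trans ring fusion). C4 is set by allylic 1,3-strain in the enolate: H-5 eclipses the enolate double bond and C3, which is tethered through C10, attacks the face that leaves the ester equatorial (α) and the C4 methyl group axial (β). The step needs radical formation only at C6 (C–Se is abstracted far faster than C–Cl), addition to the electron-poor enoate rather than to the C12=C13 alkene (polarity matching), and the C4 enolate as the only carbon base, which the acetal at C7', the lack of α-hydrogens at both ketones and the potassium salt of the diosphenol secure.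

Step 25
Reactants: 41 2-(trimethylsilyl)ethyl ester and 7'-dimethyl acetal of the target
Product: 43 target CNP0269191.1, via carboxylic acid acetal 42 (not isolated)
Conditions: n-Bu4NF, THF, 0 → 23 °C; then 1 M HCl, THF/H2O, 23 °C
Reagents that add atoms: water (O)
Why: Fluoride attacks silicon and fragments the 2-(trimethylsilyl)ethyl ester to the carboxylate, ethene and Me3SiF without attack at the hindered C18 carbonyl, and dilute acid then hydrolyses the dimethyl acetal without isomerising the exocyclic alkene.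

## Compound list

1 | 2-isopropylanisole | COc1ccccc1C(C)C | starting material
2 | 4-(chloromethyl)-1-methoxy-2-(propan-2-yl)benzene | COc1ccc(CCl)cc1C(C)C | intermediate
3 | geranyl chloride, (2E)-1-chloro-3,7-dimethylocta-2,6-diene | CC(C)=CCC/C(C)=C/CCl | starting material
4 | [4-methoxy-3-(propan-2-yl)benzyl]magnesium chloride | COc1ccc(C[Mg]Cl)cc1C(C)C | intermediate
5 | 4-[(3E)-4,8-dimethylnona-3,7-dien-1-yl]-1-methoxy-2-(propan-2-yl)benzene | COc1ccc(CC/C=C(\C)CCC=C(C)C)cc1C(C)C | intermediate
6 | ferruginol methyl ether, (4bS,8aS)-3-methoxy-4b,8,8-trimethyl-2-(propan-2-yl)-4b,5,6,7,8,8a,9,10-octahydrophenanthrene | COc1cc2c(cc1C(C)C)CC[C@H]1C(C)(C)CCC[C@]21C | intermediate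
7 | sugiol methyl ether, 12-methoxyabieta-8,11,13-trien-7-one | COc1cc2c(cc1C(C)C)C(=O)C[C@H]1C(C)(C)CCC[C@]21C | intermediate
8 | 12-methoxy-6-(trifluoroacetyl)abieta-8,11,13-trien-7-one | COc1cc2c(cc1C(C)C)C(=O)C(C(=O)C(F)(F)F)[C@H]1C(C)(C)CCC[C@]21C | intermediate
9 | 6-diazo-12-methoxyabieta-8,11,13-trien-7-one | COc1cc2c(cc1C(C)C)C(=O)C(=[N+]=[N-])[C@H]1C(C)(C)CCC[C@]21C | intermediate
10 | ring-contracted ketene, [(4aS,9aS)-6-methoxy-1,1,4a-trimethyl-7-(propan-2-yl)-1,2,3,4,4a,9a-hexahydro-9H-fluoren-9-ylidene]methanone | COc1cc2c(cc1C(C)C)C(=C=O)[C@H]1C(C)(C)CCC[C@]21C | intermediate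
11 | methyl (4aS,9R,9aS)-6-methoxy-1,1,4a-trimethyl-7-(propan-2-yl)-2,3,4,4a,9,9a-hexahydro-1H-fluorene-9-carboxylate | COc1cc2c(cc1C(C)C)[C@H](C(=O)OC)[C@H]1C(C)(C)CCC[C@]21C | intermediate
12 | methyl (4aS,9R,9aS)-6-hydroxy-1,1,4a-trimethyl-7-(propan-2-yl)-2,3,4,4a,9,9a-hexahydro-1H-fluorene-9-carboxylate | Oc1cc2c(cc1C(C)C)[C@H](C(=O)OC)[C@H]1C(C)(C)CCC[C@]21C | intermediate
13 | (4aS,9R,9aS)-9-(hydroxymethyl)-1,1,4a-trimethyl-7-(propan-2-yl)-2,3,4,4a,9,9a-hexahydro-1H-fluoren-6-ol | Oc1cc2c(cc1C(C)C)[C@H](CO)[C@H]1C(C)(C)CCC[C@]21C | intermediate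
14 | ortho-quinone aldehyde, (4aS,9R,9aS)-1,1,4a-trimethyl-5,6-dioxo-7-(propan-2-yl)-2,3,4,4a,5,6,9,9a-octahydro-1H-fluorene-9-carbaldehyde | O=C1C(=O)C2=C(C=C1C(C)C)[C@H](C=O)[C@H]1C(C)(C)CCC[C@]21C | intermediate
15 | arylthio catechol, (4aS,9R,9aS)-5,6-dihydroxy-1,1,4a-trimethyl-8-[(pentafluorophenyl)sulfanyl]-7-(propan-2-yl)-2,3,4,4a,9,9a-hexahydro-1H-fluorene-9-carbaldehyde | Oc1c(O)c2c(c(Sc3c(F)c(F)c(F)c(F)c3F)c1C(C)C)[C@H](C=O)[C@H]1C(C)(C)CCC[C@]21C | intermediate
16 | arylthio ortho-quinone, 8-[(pentafluorophenyl)sulfanyl] derivative of 14 | O=C1C(=O)C2=C(C(Sc3c(F)c(F)c(F)c(F)c3F)=C1C(C)C)[C@H](C=O)[C@H]1C(C)(C)CCC[C@]21C | intermediate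
17 | hydroxy-para-quinone aldehyde of the taiwaniaquinone type, (4aS,9R,9aS)-6-hydroxy-1,1,4a-trimethyl-5,8-dioxo-7-(propan-2-yl)-2,3,4,4a,5,8,9,9a-octahydro-1H-fluorene-9-carbaldehyde | CC(C)C1=C(O)C(=O)C2=C(C1=O)[C@H](C=O)[C@H]1C(C)(C)CCC[C@]21C | intermediate
18 | 5-chloropent-1-yne | ClCCCC#C | starting material
19 | [(1E)-5-chloro-2-methylpent-1-en-1-yl]dimethylalumane | C[Al](C)/C=C(\C)CCCCl | intermediate
20 | (3E)-7-chloro-4-methylhept-3-en-2-one | CC(=O)/C=C(\C)CCCCl | intermediate
21 | (2R,3E)-7-chloro-4-methylhept-3-en-2-ol | C[C@@H](O)/C=C(\C)CCCCl | intermediate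
22 | hex-4-ynoic acid | CC#CCCC(=O)O | starting material
23 | (2R,3E)-7-chloro-4-methylhept-3-en-2-yl hex-4-ynoate | CC#CCCC(=O)O[C@H](C)/C=C(\C)CCCCl | intermediate
24 | Z tert-butyldimethylsilyl ketene acetal of 23 | CC#CC/C=C(\O[Si](C)(C)C(C)(C)C)O[C@H](C)/C=C(\C)CCCCl | intermediate
25 | tert-butyldimethylsilyl ester of 26 | C/C=C/[C@](C)(CCCCl)[C@H](C(=O)O[Si](C)(C)C(C)(C)C)CC#CC | intermediate
26 | (2R,3S,4E)-2-(but-2-yn-1-yl)-3-(3-chloropropyl)-3-methylhex-4-enoic acid | C/C=C/[C@](C)(CCCCl)[C@H](C(=O)O)CC#CC | intermediate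
27 | (2R,3S,4E)-2-(but-2-yn-1-yl)-3-(3-chloropropyl)-N-methoxy-N,3-dimethylhex-4-enamide | C/C=C/[C@](C)(CCCCl)[C@H](C(=O)N(C)OC)CC#CC | intermediate
28 | (2R,3R)-2-(but-2-yn-1-yl)-6-chloro-3-formyl-N-methoxy-N,3-dimethylhexanamide | O=C[C@](C)(CCCCl)[C@H](C(=O)N(C)OC)CC#CC | intermediate
29 | triethyl 2-phosphonopropionate | CCOC(=O)C(C)P(=O)(OCC)OCC | starting material
30 | 2-(trimethylsilyl)ethanol | C[Si](C)(C)CCO | starting material
31 | 2-(trimethylsilyl)ethyl 2-(diethoxyphosphoryl)propanoate | CCOP(=O)(OCC)C(C)C(=O)OCC[Si](C)(C)C | intermediate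
32 | 2-(trimethylsilyl)ethyl (2E,4S,5R)-4-(3-chloropropyl)-5-[methoxy(methyl)carbamoyl]-2,4-dimethylnon-2-en-7-ynoate | C[Si](C)(C)CCOC(=O)/C(C)=C/[C@](C)(CCCCl)[C@H](C(=O)N(C)OC)CC#CC | intermediate
33 | 2-(trimethylsilyl)ethyl (2E,4S,5R)-5-(but-2-yn-1-yl)-4-(3-chloropropyl)-2,4-dimethyl-6-oxoocta-2,7-dienoate | C[Si](C)(C)CCOC(=O)/C(C)=C/[C@](C)(CCCCl)[C@H](C(=O)C=C)CC#CC | intermediate
34 | 2-(trimethylsilyl)ethyl (2E,4S,5R)-5-(but-2-yn-1-yl)-4-(3-chloropropyl)-2,4-dimethyl-6-oxo-8-(phenylselanyl)oct-2-enoate | C[Si](C)(C)CCOC(=O)/C(C)=C/[C@](C)(CCCCl)[C@H](C(=O)CC[Se]c1ccccc1)CC#CC | intermediate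
35 | 2-(trimethylsilyl)ethyl (2E,4S,5S)-5-(but-2-yn-1-yl)-4-(3-chloropropyl)-2,4-dimethyl-6-methylidene-8-(phenylselanyl)oct-2-enoate | C[Si](C)(C)CCOC(=O)/C(C)=C/[C@](C)(CCCCl)[C@H](C(=C)CC[Se]c1ccccc1)CC#CC | intermediate
36 | E alkenylzirconocene chloride from 35, zirconium on C13 | C[Si](C)(C)CCOC(=O)/C(C)=C/[C@](C)(CCCCl)[C@H](C(=C)CC[Se]c1ccccc1)C/C=C(\C)[Zr](Cl)(C1C=CC=C1)C1C=CC=C1 | intermediate
37 | 2-(trimethylsilyl)ethyl (2E,4S,5S,7E)-4-(3-chloropropyl)-2,4,8-trimethyl-5-[4-(phenylselanyl)but-1-en-2-yl]deca-2,7,9-trienoate | C[Si](C)(C)CCOC(=O)/C(C)=C/[C@](C)(CCCCl)[C@H](C(=C)CC[Se]c1ccccc1)C/C=C(\C)C=C | intermediate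
38 | 5+2 cycloadduct: bicyclo[3.2.1]octenedione with bonds C14–C8' and C15–C13', 11'-enol, 12',14'-dione, free 7'-aldehyde; acyclic labdane chain with C5=C4 enoate, C3 chloride, C6 phenylselanyl and C8 methylene | C[Si](C)(C)CCOC(=O)/C(C)=C/[C@](C)(CCCCl)[C@H](C(=C)CC[Se]c1ccccc1)C/C=C(\C)[C@H]1C[C@@]2(C(C)C)C(=O)C(O)=C3[C@@]1(C2=O)[C@H](C=O)[C@H]1C(C)(C)CCC[C@]31C | intermediate
39 | 7'-dimethyl acetal of cycloadduct 38 | C[Si](C)(C)CCOC(=O)/C(C)=C/[C@](C)(CCCCl)[C@H](C(=C)CC[Se]c1ccccc1)C/C=C(\C)[C@H]1C[C@@]2(C(C)C)C(=O)C(O)=C3[C@@]1(C2=O)[C@H](C(OC)OC)[C@H]1C(C)(C)CCC[C@]31C | intermediate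
40 | ring-B monocycle: ring B closed (C5–C6), ring A open with C3 chloride and C4–H ester (both C4 epimers), 7'-dimethyl acetal | C=C1CC[C@@H](C(C)C(=O)OCC[Si](C)(C)C)[C@](C)(CCCCl)[C@H]1C/C=C(\C)[C@H]1C[C@@]2(C(C)C)C(=O)C(O)=C3[C@@]1(C2=O)[C@H](C(OC)OC)[C@H]1C(C)(C)CCC[C@]31C | intermediate
41 | 2-(trimethylsilyl)ethyl ester and 7'-dimethyl acetal of the target | C=C1CC[C@@H]2[C@](C)(CCC[C@@]2(C)C(=O)OCC[Si](C)(C)C)[C@H]1C/C=C(\C)[C@H]1C[C@@]2(C(C)C)C(=O)C(O)=C3[C@@]1(C2=O)[C@H](C(OC)OC)[C@H]1C(C)(C)CCC[C@]31C | intermediate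
42 | 7'-dimethyl acetal of the target (free C18 acid) | C=C1CC[C@@H]2[C@](C)(CCC[C@@]2(C)C(=O)O)[C@H]1C/C=C(\C)[C@H]1C[C@@]2(C(C)C)C(=O)C(O)=C3[C@@]1(C2=O)[C@H](C(OC)OC)[C@H]1C(C)(C)CCC[C@]31C | intermediate
43 | target CNP0269191.1 | C=C1CC[C@@H]2[C@](C)(CCC[C@@]2(C)C(=O)O)[C@H]1C/C=C(\C)[C@H]1C[C@@]2(C(C)C)C(=O)C(O)=C3[C@@]1(C2=O)[C@H](C=O)[C@H]1C(C)(C)CCC[C@]31C | target

## Step count and risks

Total step count: 25. Longest linear sequence: 15 steps (steps 10–15 and 17–25).

Three steps most likely to fail: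

1. Step 22 (proposed new method). What may go wrong: competing Diels–Alder addition of the diene to the quinone, a Lewis-acid carbonyl-ene or Prins reaction of the 7'-aldehyde with a nearby alkene, reaction at the C8=C17 alkene, or poor regio- and facial selectivity. Fallback with known chemistry, setting out from 17: the hydroxyl group is alkylated (4-MeOC6H4CH2Cl, Ag2O, CH2Cl2) to the 12'-O-(4-methoxybenzyl) ether F1. F1 and 37 are then combined under the TiCl4/Ti(OiPr)4-promoted [5+2] cycloaddition of 2-alkoxy-1,4-benzoquinones with cation-stabilising alkenes (CH2Cl2, −78 °C), in which the oxocarbenium adduct loses the benzyl group. The fallback comes back to the route at 38.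

2. Step 24 (key step). What may go wrong: hydrogen transfer to the C6 radical before it cyclises, hydrogen abstraction from allylic C11, addition to the C12=C13 alkene or hydrosilylation of the C8=C17 alkene on the elaborate adduct, or proton quench of the enolate before alkylation. Fallback, setting out from 35: ring B is closed before the cycloaddition. Bu3SnH and AIBN (benzene, 80 °C, slow addition) should give the ring-B monocycle with butynyl side chain F3. Hydrozirconation and Negishi vinylation as in step 21 give the monocyclic triene F4. The BF3·OEt2 cycloaddition with 17 as in step 22 gives the adduct F5, and acetalisation as in step 23 comes back to the route at 40, now isolated. Ring A is then closed as a separate operation with KN(SiMe3)2 (THF/DMPU, −78 → 0 °C) to give 41.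

3. Step 9. What may go wrong: over-oxidation, incomplete thiol exchange, or base-induced enolisation of the aldehyde towards a quinone methide during the multi-stage one-pot oxidation. Fallback, setting out from 13: (KSO3)2NO (KH2PO4 buffer, acetone/H2O) oxidises only the phenol to the ortho-quinone alcohol F6. Thiele–Winter acetoxylation (Ac2O, BF3·OEt2, 0 °C) gives the 11',12',14'-triacetoxy arene with acetylated primary alcohol F7. Methanolysis under air (K2CO3, MeOH) gives the hydroxy-para-quinone alcohol F8. Dess–Martin periodinane (CH2Cl2, 0 °C) then oxidises the primary alcohol, and the fallback comes back to the route at 17.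

## Further compounds

F1 | step 22 | 12'-O-(4-methoxybenzyl) ether of quinone 17 | CC(C)C1=C(OCc2ccc(OC)cc2)C(=O)C2=C(C1=O)[C@H](C=O)[C@H]1C(C)(C)CCC[C@]21C
F3 | step 24 | ring-B monocycle with butynyl side chain, C3 chloride and C4–H ester (both C4 epimers) | C=C1CC[C@@H](C(C)C(=O)OCC[Si](C)(C)C)[C@](C)(CCCCl)[C@H]1CC#CC
F4 | step 24 | ring-B monocyclic triene with C12–C15 diene | C=C1CC[C@@H](C(C)C(=O)OCC[Si](C)(C)C)[C@](C)(CCCCl)[C@H]1C/C=C(\C)C=C
F5 | step 24 | 5+2 cycloadduct of F4 and 17 with free 7'-aldehyde | C=C1CC[C@@H](C(C)C(=O)OCC[Si](C)(C)C)[C@](C)(CCCCl)[C@H]1C/C=C(\C)[C@H]1C[C@@]2(C(C)C)C(=O)C(O)=C3[C@@]1(C2=O)[C@H](C=O)[C@H]1C(C)(C)CCC[C@]31C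
F6 | step 9 | ortho-quinone alcohol, 9-(hydroxymethyl) analogue of 14 | O=C1C(=O)C2=C(C=C1C(C)C)[C@H](CO)[C@H]1C(C)(C)CCC[C@]21C
F7 | step 9 | 11',12',14'-triacetoxy arene with 7'-acetate | CC(=O)Oc1c(OC(C)=O)c2c(c(OC(C)=O)c1C(C)C)[C@H](COC(C)=O)[C@H]1C(C)(C)CCC[C@]21C
F8 | step 9 | hydroxy-para-quinone alcohol, 9-(hydroxymethyl) analogue of 17 | CC(C)C1=C(O)C(=O)C2=C(C1=O)[C@H](CO)[C@H]1C(C)(C)CCC[C@]21C
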